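**Plan**

1. Labels: ring A is the cyclohexene C1–C6 (C1 carries the propanoate carbon Cα, C2 the quaternary carbon Cq of ring C, C3 and C4 are CH2, C5 carries the lactone carbonyl carbon C7, C6 the lactol carbon C8); ring B is the lactol-lactone; ring C is the trimethylcyclohexane.
2. Retrosynthesis: the lactol O–benzyl bond, then the C7–O bond of ring B (oxygen insertion), then C5–C7 and C6–C8 together (alkoxyketene plus the diene C2=C1–C6=C5), then Cα–CH3, C1–CH2 (dienyl triflate coupling), the ring A unsaturation (an anisole), the gem-dimethyl carbon of ring C and the Cq–aryl bond.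
3. Forward: ring C with Cq is built first on 3-methylcyclohexenone, the anisole is turned into ring A (Birch reduction, enone, dienyl triflate), the side chain is attached and methylated, the four-membered ring is closed on C5=C6 and then expanded to ring B.
4. Enabling feature: ring B is cis-fused to ring A with its acyl carbon on C5 and its acetal carbon on C6, the allylic position next to the tetrasubstituted C1=C2 bond; this is where a ketene carbonyl carbon and its substituted carbon end up on the terminal double bond of a 1,3-diene.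
5. Stereochemistry: Cq comes from a rhodium–(S)-BINAP conjugate arylation, Cα from an oxazolidinone-directed methylation, C5 and C6 from suprafacial addition on the diene face anti to the Cα methyl, and C8 from the endo preference of the ketene substituent followed by retention in the oxygen insertion.

Key step: step 11

Remark: the lactol carbon C8 can equilibrate through the open aldehyde acid, so it is assumed to hold the drawn configuration once set and is liberated last under neutral conditions.
Remark: the sense of induction in step 1 is assigned by analogy with rhodium–BINAP arylations of cyclohex-2-enone; the ligand antipode is to be used if the opposite sense is found.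

**Step 1**
Reactants: 1 2-bromoanisole; 2 3-methylcyclohex-2-en-1-one
Product: 6 ketone (3S)-3-(2-methoxyphenyl)-3-methylcyclohexan-1-one, via aryllithium 3 (not isolated), via arylalane 4 (not isolated), via aluminium enolate 5 (not isolated)
Conditions: n-BuLi, Et2O, −78 → 0 °C; Me2AlCl, 0 °C → rt; then 2, [RhCl(cod)]2 (2.5 mol%), (S)-BINAP (6 mol%), THF, 60 °C; aq. HCl
Reagents that add atoms: none
Why: Rhodium–BINAP-catalysed asymmetric conjugate addition of an aryl(dimethyl)alane to a β-methyl cycloalkenone is an established route to aryl-bearing quaternary centres that tolerates ortho substituents; the bisphosphine selects the enone face so that Cq is formed as (S), and the methoxy group is carried along as the future C1 oxygen.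

**Step 2**
Reactants: 6 ketone (3S)-3-(2-methoxyphenyl)-3-methylcyclohexan-1-one
Product: 7 anisole 1-methoxy-2-[(1S)-1,3,3-trimethylcyclohexyl]benzene
Conditions: Me2Zn, TiCl4, CH2Cl2, −40 °C → rt
Reagents that add atoms: dimethylzinc, C[Zn]C
Why: Reetz geminal dimethylation, in which Me2TiCl2 made from Me2Zn and TiCl4 adds one methyl to the carbonyl, ionises the titanium alkoxide and delivers the second methyl, turns the ketone carbon directly into the C(CH3)2 carbon of ring C without touching Cq; the only arene position within reach of the transient cation is meta to OMe and unactivated.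

**Step 3**
Reactants: 7 anisole 1-methoxy-2-[(1S)-1,3,3-trimethylcyclohexyl]benzene
Product: 10 enone 6-[(1S)-1,3,3-trimethylcyclohexyl]cyclohex-2-en-1-one, via dihydroanisole 8 (not isolated), via unconjugated enone 9 (not isolated)
Conditions: Li, NH3(l), t-BuOH, THF, −78 → −33 °C; NH4Cl; then 2 M HCl, THF, rt
Reagents that add atoms: water, O
Why: Birch reduction of an ortho-alkylanisole keeps OMe and the alkyl group on one double bond (C1=C2) and reduces C3 and C6, and acid then hydrolyses the enol ether and draws the C4=C5 bond into conjugation as C5=C6, the standard way to 6-substituted cyclohex-2-enones; the stereocentre so created at C2 is a mixture that is erased in step 4.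

**Step 4**
Reactants: 10 enone 6-[(1S)-1,3,3-trimethylcyclohexyl]cyclohex-2-en-1-one
Product: 12 dienyl triflate 2-[(1S)-1,3,3-trimethylcyclohexyl]cyclohexa-1,5-dien-1-yl trifluoromethanesulfonate, via lithium dienolate 11 (not isolated)
Conditions: LiN(i-Pr)2, THF, −78 °C; PhNTf2, −78 → 0 °C
Reagents that add atoms: N-phenylbis(trifluoromethanesulfonimide), O=S(=O)(N(c1ccccc1)S(=O)(=O)C(F)(F)F)C(F)(F)F
Why: Kinetic deprotonation of a cyclohex-2-enone by a lithium amide at −78 °C removes the α′ hydrogen (C2–H) and not the γ hydrogens, and O-sulfonylation of the cross-conjugated dienolate with PhNTf2 (enol triflate formation) fixes the C2=C1–C6=C5 diene with a leaving group on C1.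

**Step 5**
Reactants: 12 dienyl triflate 2-[(1S)-1,3,3-trimethylcyclohexyl]cyclohexa-1,5-dien-1-yl trifluoromethanesulfonate; 13 methyl bromoacetate
Product: 15 dienylacetate methyl 2-{2-[(1S)-1,3,3-trimethylcyclohexyl]cyclohexa-1,5-dien-1-yl}acetate, via zinc reagent 14 (not isolated)
Conditions: Zn dust (Me3SiCl-activated), THF, 40 °C; then 12, Pd(dba)2 (5 mol%), XPhos (10 mol%), THF, 60 °C
Reagents that add atoms: none
Why: Palladium-catalysed cross-coupling of a Reformatsky reagent with an alkenyl triflate (a Negishi-type coupling of a zinc ester enolate) joins C1 to a small primary carbon nucleophile, and a bulky biarylphosphine is chosen to drive transmetalation and reductive elimination beside the tert-alkyl group on C2.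

**Step 6**
Reactants: 15 dienylacetate methyl 2-{2-[(1S)-1,3,3-trimethylcyclohexyl]cyclohexa-1,5-dien-1-yl}acetate
Product: 16 dienylacetic acid 2-{2-[(1S)-1,3,3-trimethylcyclohexyl]cyclohexa-1,5-dien-1-yl}acetic acid
Conditions: LiOH, THF/MeOH/H2O, 0 °C → rt; then 1 M HCl, 0 °C
Reagents that add atoms: lithium hydroxide, [Li+].[OH-]
Why: Saponification of the methyl ester with LiOH at 0 °C is faster than deprotonation at the allylic α-carbon, so the diene should stay where it is.

**Step 7**
Reactants: 16 dienylacetic acid 2-{2-[(1S)-1,3,3-trimethylcyclohexyl]cyclohexa-1,5-dien-1-yl}acetic acid; 17 auxiliary (4R)-4-benzyl-1,3-oxazolidin-2-one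
Product: 19 imide (4R)-4-benzyl-3-(2-{2-[(1S)-1,3,3-trimethylcyclohexyl]cyclohexa-1,5-dien-1-yl}acetyl)-1,3-oxazolidin-2-one, via pivalic mixed anhydride 18 (not isolated)
Conditions: t-BuCOCl, Et3N, THF, −20 °C; then 17, LiCl, rt
Reagents that add atoms: none
Why: N-Acylation of the oxazolidinone through the mixed pivalic anhydride under LiCl/Et3N activation attaches the auxiliary without a strong base that could move the β,γ-double bond.

**Step 8**
Reactants: 19 imide (4R)-4-benzyl-3-(2-{2-[(1S)-1,3,3-trimethylcyclohexyl]cyclohexa-1,5-dien-1-yl}acetyl)-1,3-oxazolidin-2-one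
Product: 21 methylated imide (4R)-4-benzyl-3-[(2R)-2-{2-[(1S)-1,3,3-trimethylcyclohexyl]cyclohexa-1,5-dien-1-yl}propanoyl]-1,3-oxazolidin-2-one, via sodium enolate 20 (not isolated)
Conditions: NaN(SiMe3)2, THF, −78 °C; MeI, −78 → −40 °C
Reagents that add atoms: iodomethane, CI
Why: Evans asymmetric alkylation: the chelated (Z)-sodium enolate is methylated at the α-carbon on the face away from the benzyl group, which with the (4R) auxiliary gives (R) at Cα, the minor epimer being removed by chromatography.

**Step 9**
Reactants: 21 methylated imide (4R)-4-benzyl-3-[(2R)-2-{2-[(1S)-1,3,3-trimethylcyclohexyl]cyclohexa-1,5-dien-1-yl}propanoyl]-1,3-oxazolidin-2-one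
Product: 23 acid (2R)-2-{2-[(1S)-1,3,3-trimethylcyclohexyl]cyclohexa-1,5-dien-1-yl}propanoic acid, via lithium peroxycarboxylate 22 (not isolated)
Conditions: LiOH, 30% H2O2, THF/H2O, 0 °C; Na2SO3; HCl to pH 3
Reagents that add atoms: hydrogen peroxide, OO
Why: Hydroperoxide-mediated imide cleavage: lithium hydroperoxide attacks the exocyclic carbonyl selectively and is too weakly basic to epimerise Cα; sulfite reduces the peroxy acid and the auxiliary is recovered.

**Step 10**
Reactants: 23 acid (2R)-2-{2-[(1S)-1,3,3-trimethylcyclohexyl]cyclohexa-1,5-dien-1-yl}propanoic acid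
Product: 24 diene ester methyl (2R)-2-{2-[(1S)-1,3,3-trimethylcyclohexyl]cyclohexa-1,5-dien-1-yl}propanoate
Conditions: Me3SiCHN2, PhMe/MeOH, 0 °C
Reagents that add atoms: (trimethylsilyl)diazomethane, C[Si](C)(C)C=[N+]=[N-]
Why: Esterification with Me3SiCHN2 in methanol proceeds through protonation of the diazo compound by the acid and O-methylation of the carboxylate under neutral conditions, so Cα and the diene are not disturbed.

**Step 11**
Reactants: 24 diene ester methyl (2R)-2-{2-[(1S)-1,3,3-trimethylcyclohexyl]cyclohexa-1,5-dien-1-yl}propanoate; 25 benzyloxyacetyl chloride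
Product: 27 cyclobutanone methyl (2R)-2-{(1R,6R,8S)-8-(benzyloxy)-7-oxo-3-[(1S)-1,3,3-trimethylcyclohexyl]bicyclo[4.2.0]oct-2-en-2-yl}propanoate, via benzyloxyketene 26 (not isolated)
Conditions: 25 (slow addition), Et3N, PhMe, 70 °C
Reagents that add atoms: none
Why: Et3N dehydrochlorinates 25 to benzyloxyketene 26, which adds to the C5=C6 bond in a concerted but asynchronous (2+2) cycloaddition: its carbonyl carbon C7 bonds first to the diene terminus C5 while positive charge develops at C6, stabilised by the C1=C2 bond, and the benzyloxy-bearing carbon C8 then closes on C6; the closest known reactions are the additions of alkoxyketenes to cyclopentadiene and cyclohexa-1,3-diene. The four-membered ring is thus closed by cycloaddition, both bonds forming in one step on the same face of the alkene, which fixes the cis relationship of the hydrogens on C5 and C6. C8 is set by the usual ketene approach with its hydrogen turned toward the ring, which leaves the benzyloxy group endo (on the side of the ring A carbons C1 and C4; C8 S). The face, and with it C5 (R) and C6 (R), is chosen by Cα: allylic strain with Cq holds the Cα hydrogen in the ring plane pointing at ring C, so the methyl group covers one face and the flatter ester the other, and attack anti to the methyl gives 27; this bias is expected to be moderate, and the minor face isomer is to be removed by chromatography. Site and regioselectivity need no help beyond the substrate: the tetrasubstituted C1=C2 bond is shielded by Cq and Cα, and only attack at C5 leads to an allyl-stabilised charge.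

**Step 12**
Reactants: 27 cyclobutanone methyl (2R)-2-{(1R,6R,8S)-8-(benzyloxy)-7-oxo-3-[(1S)-1,3,3-trimethylcyclohexyl]bicyclo[4.2.0]oct-2-en-2-yl}propanoate
Product: 28 benzyl acetal lactone methyl (2R)-2-{(3R,3aR,7aR)-3-(benzyloxy)-1-oxo-5-[(1S)-1,3,3-trimethylcyclohexyl]-1,3,3a,6,7,7a-hexahydro-2-benzofuran-4-yl}propanoate
Conditions: 30% H2O2, AcOH, NaOAc, 0 °C → rt
Reagents that add atoms: hydrogen peroxide, OO
Why: Baeyer–Villiger oxidation of the strained cyclobutanone with H2O2 in buffered AcOH proceeds through the peroxide adduct, from which the oxygen-bearing carbon C8 migrates in preference to C5 and with retention, giving the acetal lactone with C8 unchanged in space, while the shielded C1=C2 bond is left alone at this temperature.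

**Step 13**
Reactants: 28 benzyl acetal lactone methyl (2R)-2-{(3R,3aR,7aR)-3-(benzyloxy)-1-oxo-5-[(1S)-1,3,3-trimethylcyclohexyl]-1,3,3a,6,7,7a-hexahydro-2-benzofuran-4-yl}propanoate
Product: 29 target methyl (2R)-2-{(3R,3aR,7aR)-3-hydroxy-1-oxo-5-[(1S)-1,3,3-trimethylcyclohexyl]-1,3,3a,6,7,7a-hexahydro-2-benzofuran-4-yl}propanoate
Conditions: H2 (1 atm), Pd/C, EtOAc, rt
Reagents that add atoms: none
Why: Hydrogenolysis over Pd/C cleaves only the O–CH2Ph bond, so the lactol is freed under neutral conditions with C8 untouched, and the tetrasubstituted C1=C2 bond is not reduced at 1 atm.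

**Compound list**

1 | 2-bromoanisole | COc1ccccc1Br | starting material
2 | 3-methylcyclohex-2-en-1-one | CC1=CC(=O)CCC1 | starting material
3 | (2-methoxyphenyl)lithium, formed in the flask | [Li]c1ccccc1OC | intermediate
4 | (2-methoxyphenyl)dimethylaluminium, formed in the flask | C[Al](C)c1ccccc1OC | intermediate
5 | dimethylaluminium enolate {[(3S)-3-(2-methoxyphenyl)-3-methylcyclohex-1-en-1-yl]oxy}dimethylaluminium, formed in the flask | COc1ccccc1[C@@]1(C)CCCC(O[Al](C)C)=C1 | intermediate
6 | (3S)-3-(2-methoxyphenyl)-3-methylcyclohexan-1-one | COc1ccccc1[C@@]1(C)CCCC(=O)C1 | intermediate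
7 | 1-methoxy-2-[(1S)-1,3,3-trimethylcyclohexyl]benzene | COc1ccccc1[C@@]1(C)CCCC(C)(C)C1 | intermediate
8 | 1-methoxy-2-[(1S)-1,3,3-trimethylcyclohexyl]cyclohexa-1,4-diene, formed in the flask | COC1=C([C@@]2(C)CCCC(C)(C)C2)CC=CC1 | intermediate
9 | 6-[(1S)-1,3,3-trimethylcyclohexyl]cyclohex-3-en-1-one (both epimers at the carbon bearing ring C), formed in the flask | O=C1CC=CCC1[C@@]1(C)CCCC(C)(C)C1 | intermediate
10 | 6-[(1S)-1,3,3-trimethylcyclohexyl]cyclohex-2-en-1-one (both epimers at the carbon bearing ring C) | O=C1C=CCCC1[C@@]1(C)CCCC(C)(C)C1 | intermediate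
11 | lithium 2-[(1S)-1,3,3-trimethylcyclohexyl]cyclohexa-1,5-dien-1-olate, formed in the flask | [Li]OC1=C([C@@]2(C)CCCC(C)(C)C2)CCC=C1 | intermediate
12 | 2-[(1S)-1,3,3-trimethylcyclohexyl]cyclohexa-1,5-dien-1-yl trifluoromethanesulfonate | O=S(=O)(OC1=C([C@@]2(C)CCCC(C)(C)C2)CCC=C1)C(F)(F)F | intermediate
13 | methyl bromoacetate | COC(=O)CBr | starting material
14 | (2-methoxy-2-oxoethyl)zinc bromide, formed in the flask | COC(=O)C[Zn]Br | intermediate
15 | methyl 2-{2-[(1S)-1,3,3-trimethylcyclohexyl]cyclohexa-1,5-dien-1-yl}acetate | COC(=O)CC1=C([C@@]2(C)CCCC(C)(C)C2)CCC=C1 | intermediate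
16 | 2-{2-[(1S)-1,3,3-trimethylcyclohexyl]cyclohexa-1,5-dien-1-yl}acetic acid | OC(=O)CC1=C([C@@]2(C)CCCC(C)(C)C2)CCC=C1 | intermediate
17 | (4R)-4-benzyl-1,3-oxazolidin-2-one | O=C1N[C@H](Cc2ccccc2)CO1 | starting material
18 | mixed anhydride of 16 with pivalic acid, formed in the flask | CC(C)(C)C(=O)OC(=O)CC1=C([C@@]2(C)CCCC(C)(C)C2)CCC=C1 | intermediate
19 | (4R)-4-benzyl-3-(2-{2-[(1S)-1,3,3-trimethylcyclohexyl]cyclohexa-1,5-dien-1-yl}acetyl)-1,3-oxazolidin-2-one | O=C(CC1=C([C@@]2(C)CCCC(C)(C)C2)CCC=C1)N1[C@H](Cc2ccccc2)COC1=O | intermediate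
20 | sodium (Z)-enolate of 19, formed in the flask | [Na]O/C(=C\C1=C([C@@]2(C)CCCC(C)(C)C2)CCC=C1)N1[C@H](Cc2ccccc2)COC1=O | intermediate
21 | (4R)-4-benzyl-3-[(2R)-2-{2-[(1S)-1,3,3-trimethylcyclohexyl]cyclohexa-1,5-dien-1-yl}propanoyl]-1,3-oxazolidin-2-one | O=C([C@H](C)C1=C([C@@]2(C)CCCC(C)(C)C2)CCC=C1)N1[C@H](Cc2ccccc2)COC1=O | intermediate
22 | lithium (2R)-2-{2-[(1S)-1,3,3-trimethylcyclohexyl]cyclohexa-1,5-dien-1-yl}propaneperoxoate, formed in the flask | [Li+].[O-]OC(=O)[C@H](C)C1=C([C@@]2(C)CCCC(C)(C)C2)CCC=C1 | intermediate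
23 | (2R)-2-{2-[(1S)-1,3,3-trimethylcyclohexyl]cyclohexa-1,5-dien-1-yl}propanoic acid | OC(=O)[C@H](C)C1=C([C@@]2(C)CCCC(C)(C)C2)CCC=C1 | intermediate
24 | methyl (2R)-2-{2-[(1S)-1,3,3-trimethylcyclohexyl]cyclohexa-1,5-dien-1-yl}propanoate (ring A diene ester) | COC(=O)[C@H](C)C1=C([C@@]2(C)CCCC(C)(C)C2)CCC=C1 | intermediate
25 | benzyloxyacetyl chloride | O=C(Cl)COCc1ccccc1 | starting material
26 | benzyloxyketene, formed in the flask | O=C=COCc1ccccc1 | intermediate
27 | methyl (2R)-2-{(1R,6R,8S)-8-(benzyloxy)-7-oxo-3-[(1S)-1,3,3-trimethylcyclohexyl]bicyclo[4.2.0]oct-2-en-2-yl}propanoate (cis-fused; benzyloxy group on the side of the ring A carbons) | COC(=O)[C@H](C)C1=C([C@@]2(C)CCCC(C)(C)C2)CC[C@H]2C(=O)[C@@H](OCc3ccccc3)[C@@H]12 | intermediate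
28 | methyl (2R)-2-{(3R,3aR,7aR)-3-(benzyloxy)-1-oxo-5-[(1S)-1,3,3-trimethylcyclohexyl]-1,3,3a,6,7,7a-hexahydro-2-benzofuran-4-yl}propanoate | COC(=O)[C@H](C)C1=C([C@@]2(C)CCCC(C)(C)C2)CC[C@H]2C(=O)O[C@@H](OCc3ccccc3)[C@@H]12 | intermediate
29 | methyl (2R)-2-{(3R,3aR,7aR)-3-hydroxy-1-oxo-5-[(1S)-1,3,3-trimethylcyclohexyl]-1,3,3a,6,7,7a-hexahydro-2-benzofuran-4-yl}propanoate | COC(=O)[C@H](C)C1=C([C@@]2(C)CCCC(C)(C)C2)CC[C@H]2C(=O)O[C@@H](O)[C@@H]12 | target

**Count and risks**

Total steps: 13. Longest linear sequence: 13 steps (1 and 2 to 29).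

Step 11: the remote Cα centre may discriminate poorly between the two faces of the C5=C6 bond, and oligomerisation of the ketene may outrun its addition to a hindered diene. The fallback sets out from 24 and puts a second, reagent-based bias on the ketene. Sodium 1-phenylethoxide (one enantiomer) and bromoacetic acid would give (1-phenylethoxy)acetic acid F1, and oxalyl chloride would convert it into (1-phenylethoxy)acetyl chloride F2. Et3N in the presence of 24 would release (1-phenylethoxy)ketene F3, whose (2+2) addition should give the 1-phenylethoxy cyclobutanone F4; the alcohol is taken as the enantiomer that proves to be the matched partner. H2O2 in AcOH would then give the 1-phenylethyl acetal lactone F5, and hydrogenolysis over Pd/C as in step 13 removes the benzylic group, so the route is rejoined at 29.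

Step 5: transmetalation or reductive elimination at C1 may stall beside the tert-alkyl group on C2, so that hydrolysis or reduction of the triflate takes over. The fallback sets out from 12 and replaces the carbon nucleophile by CO, which is insensitive to crowding. Hydroxycarbonylation (Pd(OAc)2, dppf, CO, KOAc, DMSO, then aqueous work-up) would give the dienoic acid F6, and oxalyl chloride its acid chloride F7. Me3SiCHN2 would give the diazoketone F8, and Wolff rearrangement (PhCO2Ag, Et3N, THF/H2O) would pass through the alkenylketene F9, which water traps as the homologous acid; this Arndt–Eistert sequence rejoins the route at 16.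

Step 4: the base may abstract a γ-proton at C4 instead of the hindered α′-proton at C2, which would lead to the linear dienyl triflate. The fallback sets out from 10 and forms the enol derivative by soft enolisation: Me3SiOTf and Et3N in CH2Cl2 would give the cross-conjugated trimethylsilyl dienol ether F10, which can be isolated, checked for regiochemistry and freed from any linear isomer. MeLi in THF then cleaves the O–Si bond and regenerates the dienolate regiospecifically, so the route is rejoined at 11 and continues to 12 with PhNTf2.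

**Further compounds**

F1 | step 11 | (1-phenylethoxy)acetic acid (matched enantiomer; the SMILES of F1–F5 omit the configuration of the 1-phenylethoxy group) | CC(OCC(=O)O)c1ccccc1
F2 | step 11 | (1-phenylethoxy)acetyl chloride | CC(OCC(=O)Cl)c1ccccc1
F3 | step 11 | (1-phenylethoxy)ketene | CC(OC=C=O)c1ccccc1
F4 | step 11 | methyl (2R)-2-{(1R,6R,8S)-7-oxo-8-(1-phenylethoxy)-3-[(1S)-1,3,3-trimethylcyclohexyl]bicyclo[4.2.0]oct-2-en-2-yl}propanoate | COC(=O)[C@H](C)C1=C([C@@]2(C)CCCC(C)(C)C2)CC[C@H]2C(=O)[C@@H](OC(C)c3ccccc3)[C@@H]12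
F5 | step 11 | methyl (2R)-2-{(3R,3aR,7aR)-1-oxo-3-(1-phenylethoxy)-5-[(1S)-1,3,3-trimethylcyclohexyl]-1,3,3a,6,7,7a-hexahydro-2-benzofuran-4-yl}propanoate | COC(=O)[C@H](C)C1=C([C@@]2(C)CCCC(C)(C)C2)CC[C@H]2C(=O)O[C@@H](OC(C)c3ccccc3)[C@@H]12
F6 | step 5 | 2-[(1S)-1,3,3-trimethylcyclohexyl]cyclohexa-1,5-diene-1-carboxylic acid | OC(=O)C1=C([C@@]2(C)CCCC(C)(C)C2)CCC=C1
F7 | step 5 | 2-[(1S)-1,3,3-trimethylcyclohexyl]cyclohexa-1,5-diene-1-carbonyl chloride | O=C(Cl)C1=C([C@@]2(C)CCCC(C)(C)C2)CCC=C1
F8 | step 5 | 2-diazo-1-{2-[(1S)-1,3,3-trimethylcyclohexyl]cyclohexa-1,5-dien-1-yl}ethan-1-one | [N-]=[N+]=CC(=O)C1=C([C@@]2(C)CCCC(C)(C)C2)CCC=C1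
F9 | step 5 | 2-{2-[(1S)-1,3,3-trimethylcyclohexyl]cyclohexa-1,5-dien-1-yl}ethen-1-one (alkenylketene) | O=C=CC1=C([C@@]2(C)CCCC(C)(C)C2)CCC=C1
F10 | step 4 | trimethyl({2-[(1S)-1,3,3-trimethylcyclohexyl]cyclohexa-1,5-dien-1-yl}oxy)silane | C[Si](C)(C)OC1=C([C@@]2(C)CCCC(C)(C)C2)CCC=C1
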